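**Plan**

1. Retrosynthesis: add back a C5=C6 double bond (with a chlorine on C6 as blocking atom), cut C10–C20 of the lactone, then the ring B bonds C7–C8 and C9–C10 ([4+2]), C5–C6 (cross-coupling) and C4–CH3 (asymmetric alkylation); ring C goes back to 1,2,4-trimethoxybenzene.
2. Forward: ring A (chiral keto ester, then vinylketene acetal) and ring C (bromoquinone) are joined by a Diels–Alder/aromatisation that makes ring B as a flat 1-naphthol; the lactone ring is closed next, and the C5=C6 bond is reduced last.
3. Enabling feature: in ring B, C10 is para to the C7 oxygen and 1,3 to C4. With ring B aromatic (C7–OH, C5=C6) and ring C as hydroquinone, C10 is the para carbon of a naphtholate, and the C4 carboxyl (C19), carrying C20 as a chloromethyl ester, hangs over it.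
4. Closing C10–C20 therefore dearomatises ring B and gives at once the quaternary C10, the bridged δ-lactone (C10–C20–O–C19–C4–C5) and the C7 ketone, from a precursor with one stereocentre.
5. Stereochemistry: C4 from a valine-enamine methylation; C10 relayed from C4 by the tether; C5 from dissolving-metal protonation (trans A/B).

Key step: step 12

Remark: C1 to C20 are abietane locants of the target (C4 bears CH3 and the C19 carbonyl, C10 bears C20; ring A = C1–C5, C10; ring B = C5–C10; ring C aromatic).
Assumption: the D-valine tert-butyl ester enamine methylation in toluene/HMPA is taken to give the (S)-keto ester 9; the facial sense of this alkylation depends on the lithium ligand, so the ligand (or the L-valine ester) that gives (S) is the one to use.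

**Step 1**
Reactants: 1 1,2,4-trimethoxybenzene
Product: 2 2-(2,3,6-trimethoxyphenyl)propan-2-ol
Conditions: n-BuLi, THF, 0 °C to rt; acetone, −78 °C to rt
Reagents that add atoms: acetone CC(C)=O
Why: Directed ortho-metalation, since the C3–H between two methoxy groups is the most acidic ring position of 1, followed by 1,2-addition of the aryllithium to acetone.

**Step 2**
Reactants: 2 2-(2,3,6-trimethoxyphenyl)propan-2-ol
Product: 3 1,2,4-trimethoxy-3-(propan-2-yl)benzene
Conditions: Et3SiH, CF3CO2H, CH2Cl2, 0 °C to rt
Reagents that add atoms: none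
Why: Ionic hydrogenation, in which acid ionises the tertiary benzylic alcohol to a cation stabilised by two ortho methoxy groups and the silane delivers hydride.

**Step 3**
Reactants: 3 1,2,4-trimethoxy-3-(propan-2-yl)benzene
Product: 4 1-bromo-2,4,5-trimethoxy-3-(propan-2-yl)benzene
Conditions: NBS, MeCN, 0 °C to rt
Reagents that add atoms: N-bromosuccinimide O=C1CCC(=O)N1Br
Why: Electrophilic aromatic bromination should go to the free position that is ortho to one methoxy group and para to another, the other free position having only one ortho oxygen donor.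

**Step 4**
Reactants: 4 1-bromo-2,4,5-trimethoxy-3-(propan-2-yl)benzene
Product: 5 2-bromo-5-methoxy-6-(propan-2-yl)cyclohexa-2,5-diene-1,4-dione
Conditions: (NH4)2Ce(NO3)6, MeCN/H2O, 0 °C
Reagents that add atoms: water O
Why: Oxidative demethylation of the para-dimethoxy pair by the tetravalent cerium salt should give the para-quinone, the third methoxy group surviving as a vinylogous ester.

**Step 5**
Reactants: 6 tert-butyl 2-oxocyclohexane-1-carboxylate
Product: 9 tert-butyl (1S)-1-methyl-2-oxocyclohexane-1-carboxylate, via valine enamine 7 (not isolated), via methylated ketimine 8 (not isolated)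
Conditions: D-valine tert-butyl ester, BF3·OEt2 (cat.), benzene, reflux, −H2O; LiN(iPr)2, toluene, −78 °C; HMPA, MeI, −78 °C; 1 M HCl, rt
Reagents that add atoms: iodomethane CI; water O
Why: Asymmetric alkylation of a chiral lithio-enamine, in which the valine ester carbonyl chelates lithium while HMPA, bound to lithium on the side away from the isopropyl group, blocks one face of the aza-enolate, so that MeI should enter from the other (Re) face and set the quaternary C4 centre (S) before mild acid hydrolysis releases the auxiliary.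

**Step 6**
Reactants: 9 tert-butyl (1S)-1-methyl-2-oxocyclohexane-1-carboxylate
Product: 10 tert-butyl (1S)-1-methyl-2-{[(trifluoromethyl)sulfonyl]oxy}cyclohex-2-ene-1-carboxylate
Conditions: KN(SiMe3)2, THF, −78 °C; PhNTf2, −78 to 0 °C
Reagents that add atoms: N-phenylbis(trifluoromethanesulfonimide) O=S(=O)(N(c1ccccc1)S(=O)(=O)C(F)(F)F)C(F)(F)F
Why: The ketone can enolise only away from the quaternary carbon, so deprotonation and O-triflation should give a single enol triflate.

**Step 7**
Reactants: 10 tert-butyl (1S)-1-methyl-2-{[(trifluoromethyl)sulfonyl]oxy}cyclohex-2-ene-1-carboxylate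
Product: 11 tert-butyl (1S)-2-(2-methoxy-2-oxoethyl)-1-methylcyclohex-2-ene-1-carboxylate
Conditions: BrZnCH2CO2Me, Pd2(dba)3 (cat.), XPhos, THF, 60 °C
Reagents that add atoms: bromo(2-methoxy-2-oxoethyl)zinc COC(=O)C[Zn]Br
Why: Negishi-type coupling of the enol triflate with a Reformatsky zinc enolate under zerovalent palladium catalysis should form the C5–C6 bond, and the neighbouring quaternary centre cannot epimerise.

**Step 8**
Reactants: 11 tert-butyl (1S)-2-(2-methoxy-2-oxoethyl)-1-methylcyclohex-2-ene-1-carboxylate
Product: 12 tert-butyl (1S)-2-(1-chloro-2-methoxy-2-oxoethyl)-1-methylcyclohex-2-ene-1-carboxylate (both epimers at the CHCl carbon)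
Conditions: LiN(iPr)2, THF, −78 °C; Cl3CCCl3, −78 °C
Reagents that add atoms: hexachloroethane ClC(Cl)(Cl)C(Cl)(Cl)Cl
Why: Deprotonation of the doubly activated CH2 gives a lithium dienolate, which should be chlorinated at its α-carbon (kinetic α-selectivity of dienolates); this chlorine later blocks C6.

**Step 9**
Reactants: 12 tert-butyl (1S)-2-(1-chloro-2-methoxy-2-oxoethyl)-1-methylcyclohex-2-ene-1-carboxylate; 5 2-bromo-5-methoxy-6-(propan-2-yl)cyclohexa-2,5-diene-1,4-dione
Product: 15 tert-butyl (1S)-10-chloro-9-hydroxy-6-methoxy-1-methyl-5,8-dioxo-7-(propan-2-yl)-1,2,3,4,5,8-hexahydrophenanthrene-1-carboxylate, via chlorovinylketene silyl acetal 13 (not isolated), via Diels–Alder adduct 14 (not isolated)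
Conditions: LiN(iPr)2, THF, −78 °C; Me3SiCl; volatiles removed, pentane filtrate; then 5, CH2Cl2, −40 °C to rt; Et3N; SiO2, H2O
Reagents that add atoms: none
Why: Diels–Alder benzannulation of a vinylketene acetal with a haloquinone, in which the nucleophilic diene terminus (C10) should add to the unsubstituted carbon of the bromo-alkene so that the acetal carbon (C7) ends on the bromine-bearing carbon, and loss of HBr and then MeOH aromatises ring B to the peri-hydroxy naphthoquinone without touching C4.

**Step 10**
Reactants: 15 tert-butyl (1S)-10-chloro-9-hydroxy-6-methoxy-1-methyl-5,8-dioxo-7-(propan-2-yl)-1,2,3,4,5,8-hexahydrophenanthrene-1-carboxylate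
Product: 16 (1S)-10-chloro-9-hydroxy-6-methoxy-1-methyl-5,8-dioxo-7-(propan-2-yl)-1,2,3,4,5,8-hexahydrophenanthrene-1-carboxylic acid
Conditions: CF3CO2H, CH2Cl2, 0 °C to rt
Reagents that add atoms: none
Why: Acidolysis of the tert-butyl ester (E1 loss of isobutene) should free the hindered acid and leave quinone, chelated phenol and aryl chloride alone.

**Step 11**
Reactants: 16 (1S)-10-chloro-9-hydroxy-6-methoxy-1-methyl-5,8-dioxo-7-(propan-2-yl)-1,2,3,4,5,8-hexahydrophenanthrene-1-carboxylic acid
Product: 17 chloromethyl (1S)-10-chloro-9-hydroxy-6-methoxy-1-methyl-5,8-dioxo-7-(propan-2-yl)-1,2,3,4,5,8-hexahydrophenanthrene-1-carboxylate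
Conditions: ClCH2OSO2Cl, NaHCO3, Bu4NHSO4 (cat.), CH2Cl2/H2O, 0 °C to rt
Reagents that add atoms: chloromethyl chlorosulfate ClCOS(=O)(=O)Cl
Why: Phase-transfer O-alkylation of the carboxylate at the CH2 of the reagent (chlorosulfate leaves) should give the chloromethyl ester, the chelated, chlorine-flanked peri-OH being a far poorer nucleophile.

**Step 12**
Reactants: 17 chloromethyl (1S)-10-chloro-9-hydroxy-6-methoxy-1-methyl-5,8-dioxo-7-(propan-2-yl)-1,2,3,4,5,8-hexahydrophenanthrene-1-carboxylate
Product: 19 (4S,10S)-6-chloro-11,14-dihydroxy-12-methoxy-7-oxoabieta-5,8,11,13-tetraen-19,20-olide, via naphthalenetriol 18 (not isolated)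
Conditions: Na2S2O4, EtOAc/H2O, rt, Ar; then Cs2CO3, DMF (degassed, 0.005 M), 25 °C
Reagents that add atoms: none
Why: Dithionite reduces the quinone to the electron-rich naphthalene-1,4,5-triol 18, and carbonate then forms the naphtholate on the C7 oxygen (hydrogen-bonded to the peri C14 oxygen). Its para carbon C10 displaces chloride from the chloromethyl ester in an intramolecular SN2 C-alkylation; the closest known reaction type is the base-mediated intramolecular para-alkylative dearomatisation of phenols and naphthols by a tethered alkyl halide. The δ-lactone ring C10–C20–O–C19–C4–C5 closes in a 6-exo-tet mode (6-enolendo with respect to the naphtholate) and gives a 3-oxabicyclo[3.3.1]nonan-2-one fused to the ring B dienone, so the C7 ketone appears in the same step. The new quaternary centre C10 is controlled by C4, because the three-atom tether from the pseudoaxial C19 reaches only the face of C10 syn to C19, so C20 and C19 must be cis. The step needs C10 over C6 and C over O selectivity: C6 carries chlorine, the oxygens on C7 and C11 are out of reach of the tether, and high dilution holds back intermolecular O-alkylation. Relief of the bay strain between the C1 methylene and the C11 oxygen as C10 pyramidalises adds driving force. (The descriptor 10S in 19 only reflects the chlorine in the CIP ranking; the spatial arrangement is that of the target.)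

**Step 13**
Reactants: 19 (4S,10S)-6-chloro-11,14-dihydroxy-12-methoxy-7-oxoabieta-5,8,11,13-tetraen-19,20-olide
Product: 20 (4S,5R,10R)-11,14-dihydroxy-12-methoxy-7-oxoabieta-8,11,13-trien-19,20-olide (target)
Conditions: Li, NH3(l)/THF, t-BuOH, −78 °C; NH4Cl
Reagents that add atoms: none
Why: Dissolving-metal (Birch-type) conjugate reduction, in which the vinyl chloride is cleaved first and the enone radical anion is then protonated at C5; both faces give axial protonation with respect to ring B, and the carbanionic lobe should prefer the face anti to the electron-poor C4–C19 and C10–C20 bonds, which leads to the epimer with C6 over the lactone bridge (one syn-axial hydrogen fewer), that is the trans A/B 5α-H product, while the phenoxides protect ring C and the enolate protects C7.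

**Compound list**

1 | 1,2,4-trimethoxybenzene | COc1ccc(OC)c(OC)c1 | starting material
2 | 2-(2,3,6-trimethoxyphenyl)propan-2-ol | COc1ccc(OC)c(OC)c1C(C)(C)O | intermediate
3 | 1,2,4-trimethoxy-3-(propan-2-yl)benzene | COc1ccc(OC)c(OC)c1C(C)C | intermediate
4 | 1-bromo-2,4,5-trimethoxy-3-(propan-2-yl)benzene | COc1c(Br)cc(OC)c(OC)c1C(C)C | intermediate
5 | 2-bromo-5-methoxy-6-(propan-2-yl)cyclohexa-2,5-diene-1,4-dione | O=C1C(Br)=CC(=O)C(OC)=C1C(C)C | intermediate
6 | tert-butyl 2-oxocyclohexane-1-carboxylate | O=C1CCCCC1C(=O)OC(C)(C)C | starting material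
7 | tert-butyl 2-{[(2R)-1-tert-butoxy-3-methyl-1-oxobutan-2-yl]amino}cyclohex-1-ene-1-carboxylate (valine enamine) | CC(C)[C@@H](NC1=C(C(=O)OC(C)(C)C)CCCC1)C(=O)OC(C)(C)C | intermediate (not isolated)
8 | tert-butyl (1S)-2-{[(2R)-1-tert-butoxy-3-methyl-1-oxobutan-2-yl]imino}-1-methylcyclohexane-1-carboxylate | CC(C)[C@@H](N=C1CCCC[C@]1(C)C(=O)OC(C)(C)C)C(=O)OC(C)(C)C | intermediate (not isolated)
9 | tert-butyl (1S)-1-methyl-2-oxocyclohexane-1-carboxylate | O=C1CCCC[C@]1(C)C(=O)OC(C)(C)C | intermediate
10 | tert-butyl (1S)-1-methyl-2-{[(trifluoromethyl)sulfonyl]oxy}cyclohex-2-ene-1-carboxylate | FC(F)(F)S(=O)(=O)OC1=CCCC[C@]1(C)C(=O)OC(C)(C)C | intermediate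
11 | tert-butyl (1S)-2-(2-methoxy-2-oxoethyl)-1-methylcyclohex-2-ene-1-carboxylate | COC(=O)CC1=CCCC[C@]1(C)C(=O)OC(C)(C)C | intermediate
12 | tert-butyl (1S)-2-(1-chloro-2-methoxy-2-oxoethyl)-1-methylcyclohex-2-ene-1-carboxylate (CHCl epimers) | COC(=O)C(Cl)C1=CCCC[C@]1(C)C(=O)OC(C)(C)C | intermediate
13 | tert-butyl (1S)-2-{1-chloro-2-methoxy-2-[(trimethylsilyl)oxy]ethenyl}-1-methylcyclohex-2-ene-1-carboxylate | COC(O[Si](C)(C)C)=C(Cl)C1=CCCC[C@]1(C)C(=O)OC(C)(C)C | intermediate (not isolated)
14 | tert-butyl (1S)-8a-bromo-10-chloro-6,9-dimethoxy-1-methyl-5,8-dioxo-7-(propan-2-yl)-9-[(trimethylsilyl)oxy]-1,2,3,4,4a,4b,5,8,8a,9-decahydrophenanthrene-1-carboxylate (Diels–Alder adduct, new centres as formed) | COC1(O[Si](C)(C)C)C(Cl)=C2C(CCC[C@]2(C)C(=O)OC(C)(C)C)C3C(=O)C(OC)=C(C(C)C)C(=O)C13Br | intermediate (not isolated)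
15 | tert-butyl (1S)-10-chloro-9-hydroxy-6-methoxy-1-methyl-5,8-dioxo-7-(propan-2-yl)-1,2,3,4,5,8-hexahydrophenanthrene-1-carboxylate | COC1=C(C(C)C)C(=O)c2c(O)c(Cl)c3c(c2C1=O)CCC[C@]3(C)C(=O)OC(C)(C)C | intermediate
16 | (1S)-10-chloro-9-hydroxy-6-methoxy-1-methyl-5,8-dioxo-7-(propan-2-yl)-1,2,3,4,5,8-hexahydrophenanthrene-1-carboxylic acid | COC1=C(C(C)C)C(=O)c2c(O)c(Cl)c3c(c2C1=O)CCC[C@]3(C)C(=O)O | intermediate
17 | chloromethyl (1S)-10-chloro-9-hydroxy-6-methoxy-1-methyl-5,8-dioxo-7-(propan-2-yl)-1,2,3,4,5,8-hexahydrophenanthrene-1-carboxylate | COC1=C(C(C)C)C(=O)c2c(O)c(Cl)c3c(c2C1=O)CCC[C@]3(C)C(=O)OCCl | intermediate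
18 | chloromethyl (1S)-10-chloro-5,8,9-trihydroxy-6-methoxy-1-methyl-7-(propan-2-yl)-1,2,3,4-tetrahydrophenanthrene-1-carboxylate | COc1c(C(C)C)c(O)c2c(O)c(Cl)c3c(c2c1O)CCC[C@]3(C)C(=O)OCCl | intermediate (not isolated)
19 | (4S,10S)-6-chloro-11,14-dihydroxy-12-methoxy-7-oxoabieta-5,8,11,13-tetraen-19,20-olide | COc1c(O)c2c(c(O)c1C(C)C)C(=O)C(Cl)=C1[C@]23CCC[C@]1(C)C(=O)OC3 | intermediate
20 | (4S,5R,10R)-11,14-dihydroxy-12-methoxy-7-oxoabieta-8,11,13-trien-19,20-olide | COc1c(O)c2c(c(O)c1C(C)C)C(=O)C[C@@H]1[C@]23CCC[C@]1(C)C(=O)OC3 | target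

**Step count and risks**

Total step count: 13. Longest linear sequence: 9 steps (steps 5 to 13, from 6; the ring C branch, steps 1 to 4 and then 9 to 13, is equally long).

Steps most likely to fail:

Step 12. The closure at C10 may be too slow, because allylic strain develops between the C6 chlorine and the in-plane C4 methyl; intermolecular O-alkylation, hydrolysis of the chloromethyl ester or air oxidation of the triol anion would then take over. The fallback reverses the activation (electrophile instead of nucleophile, no base) and sets out from 17. After the same dithionite reduction, the crude triol 18 is silylated with N,O-bis(trimethylsilyl)acetamide to chloromethyl (1S)-10-chloro-6-methoxy-1-methyl-7-(propan-2-yl)-5,8,9-tris[(trimethylsilyl)oxy]-1,2,3,4-tetrahydrophenanthrene-1-carboxylate F1. AgOSO2CF3 and 2,6-di-tert-butylpyridine in CH2Cl2 at −40 °C should ionise the chloromethyl ester. The acyloxymethyl cation would be captured at C10, which is para to the C7 silyloxy group, while C6 is blocked by chlorine and screened by the silyl group. Loss of Me3SiOSO2CF3 would give the 11,14-bis(trimethylsilyl) ether of the dienone lactone F2. Aqueous citric acid removes the silyl groups, and the route is rejoined at 19.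

Step 13. Facial selectivity in the protonation of C5 may be poor, since the two faces differ only by one syn-axial hydrogen and the electronic bias, or the lactone may be opened reductively. The fallback uses catalyst control instead of substrate control and sets out from 19. Hydrogenation (H2, 50 bar, CH2Cl2) with a cationic iridium N,P-ligand complex [Ir(cod)(L*)]B[3,5-(CF3)2C6H3]4, using the ligand antipode that adds H2 to the α face of C5, should give the 6-chloro-5α-H ketone (6-chloro derivative of the target, epimers at C6) F3. Zn in AcOH then removes the α-chlorine, and the route is rejoined at 20.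

Step 9. The diene 13 is twisted (C6 chlorine against the quaternary C4), so cycloaddition may lose out to addition through the α-carbon of the ketene acetal, or HBr may cleave the tert-butyl ester before it is trapped. The fallback moves the blocking atom to after the annulation and sets out from 11. LiN(iPr)2 and Me3SiCl give tert-butyl (1S)-2-{2-methoxy-2-[(trimethylsilyl)oxy]ethenyl}-1-methylcyclohex-2-ene-1-carboxylate F4. With 5 this should give the chlorine-free Diels–Alder adduct F5 and, after Et3N and SiO2, tert-butyl (1S)-9-hydroxy-6-methoxy-1-methyl-5,8-dioxo-7-(propan-2-yl)-1,2,3,4,5,8-hexahydrophenanthrene-1-carboxylate F6. Chlorination with SO2Cl2 (CH2Cl2, 0 °C) at the only free ring B position, ortho to the chelated OH, rejoins the route at 15.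

**Further compounds**

F1 | step 12 | chloromethyl (1S)-10-chloro-6-methoxy-1-methyl-7-(propan-2-yl)-5,8,9-tris[(trimethylsilyl)oxy]-1,2,3,4-tetrahydrophenanthrene-1-carboxylate | COc1c(C(C)C)c(O[Si](C)(C)C)c2c(O[Si](C)(C)C)c(Cl)c3c(c2c1O[Si](C)(C)C)CCC[C@]3(C)C(=O)OCCl
F2 | step 12 | 11,14-bis(trimethylsilyl) ether of 19 | COc1c(O[Si](C)(C)C)c2c(c(O[Si](C)(C)C)c1C(C)C)C(=O)C(Cl)=C1[C@]23CCC[C@]1(C)C(=O)OC3
F3 | step 13 | 6-chloro derivative of 20 (5α-H, epimers at C6) | COc1c(O)c2c(c(O)c1C(C)C)C(=O)C(Cl)[C@@H]1[C@]23CCC[C@]1(C)C(=O)OC3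
F4 | step 9 | tert-butyl (1S)-2-{2-methoxy-2-[(trimethylsilyl)oxy]ethenyl}-1-methylcyclohex-2-ene-1-carboxylate | COC(O[Si](C)(C)C)=CC1=CCCC[C@]1(C)C(=O)OC(C)(C)C
F5 | step 9 | tert-butyl (1S)-8a-bromo-6,9-dimethoxy-1-methyl-5,8-dioxo-7-(propan-2-yl)-9-[(trimethylsilyl)oxy]-1,2,3,4,4a,4b,5,8,8a,9-decahydrophenanthrene-1-carboxylate | COC1(O[Si](C)(C)C)C=C2C(CCC[C@]2(C)C(=O)OC(C)(C)C)C3C(=O)C(OC)=C(C(C)C)C(=O)C13Br
F6 | step 9 | tert-butyl (1S)-9-hydroxy-6-methoxy-1-methyl-5,8-dioxo-7-(propan-2-yl)-1,2,3,4,5,8-hexahydrophenanthrene-1-carboxylate | COC1=C(C(C)C)C(=O)c2c(O)cc3c(c2C1=O)CCC[C@]3(C)C(=O)OC(C)(C)C
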